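The heptane chain is numbered from C1 on the methoxycatechol ring A to C7 on the 4-hydroxyphenyl ring B. Everything rests on disconnecting C3–C4 and C5–C6, so that the syn-1,3-diol stretch C3(OH)–C4–C5(OH)–C6–C7 comes from two acetaldehyde molecules added in turn to the carbonyl of a 3-(ring A)propanal. A single aldolase-mediated operation makes both bonds, fixes the C3 and C5 carbinols and stores C7 as a lactol closed through the C3 oxygen. The precursor is that propanal with the catechol masked as two methoxymethyl ethers. Ring B is then added at C7 as a Grignard reagent, and the surplus benzylic oxygen is removed as its acetate.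

Key step: step 5

Remark (assumption): the aldolase is taken to be an acetaldehyde-tolerant variant selected by screening for turnover of the arylpropanal, and its usual facial preference (R carbinol in each addition) is assumed to hold for this acceptor. Chain locants C1 to C7 (ring A to ring B) are used in the names of the open-chain compounds after the key step.

Design note: the methoxymethyl ethers on ring A are small, polar, and stable at pH 7.5 and to the Grignard reagent. They fall in the same acid treatment that frees the diol. The C7 oxygen is removed by hydrogenolysis of a triacetate, so that no free C3 hydroxyl can capture a C7 benzylic cation as a 2-aryltetrahydropyran. In step 7 the species present before acetylation are bromomagnesium alkoxides and are numbered and drawn as such.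

Step 1
Reactants: 1 3,4-dihydroxy-5-methoxybenzaldehyde
Product: 2 3-methoxy-4,5-bis(methoxymethoxy)benzaldehyde
Conditions: MOMCl (3 equiv), K2CO3 (4 equiv), acetone, 0 °C to rt
Reagents that add atoms: chloromethyl methyl ether, COCCl
Why: Double Williamson-type O-alkylation of the two phenoxides by the reactive α-chloro ether should proceed cleanly because the aldehyde is non-enolisable and inert to K2CO3.

Step 2
Reactants: 2 3-methoxy-4,5-bis(methoxymethoxy)benzaldehyde; 3 ethyl (triphenylphosphoranylidene)acetate
Product: 4 ethyl (E)-3-[3-methoxy-4,5-bis(methoxymethoxy)phenyl]prop-2-enoate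
Conditions: toluene, 80 °C
Reagents that add atoms: none
Why: Wittig olefination of an aromatic aldehyde with a stabilised ylide should give the E-cinnamate, and the alkene geometry is of no consequence because the double bond is saturated in the next step.

Step 3
Reactants: 4 ethyl (E)-3-[3-methoxy-4,5-bis(methoxymethoxy)phenyl]prop-2-enoate
Product: 5 ethyl 3-[3-methoxy-4,5-bis(methoxymethoxy)phenyl]propanoate
Conditions: H2 (1 atm), Pd/C, EtOAc, rt
Reagents that add atoms: none
Why: Heterogeneous catalytic hydrogenation of the conjugated C=C bond under neutral conditions should leave the ester, the arene and the aryl methoxymethyl acetals untouched.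

Step 4
Reactants: 5 ethyl 3-[3-methoxy-4,5-bis(methoxymethoxy)phenyl]propanoate
Product: 6 3-[3-methoxy-4,5-bis(methoxymethoxy)phenyl]propanal
Conditions: i-Bu2AlH (1.1 equiv), CH2Cl2, −78 °C; then MeOH, aq. potassium sodium tartrate
Reagents that add atoms: none
Why: Partial ester reduction with one equivalent of i-Bu2AlH at −78 °C should stop at the tetrahedral aluminium hemiacetal, which releases the aldehyde only on work-up.

Step 5
Reactants: 6 3-[3-methoxy-4,5-bis(methoxymethoxy)phenyl]propanal; 7 acetaldehyde (two molecules incorporated)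
Product: 10 (4R,6R)-6-{2-[3-methoxy-4,5-bis(methoxymethoxy)phenyl]ethyl}tetrahydro-2H-pyran-2,4-diol (mixture of anomers), via hydroxy aldehyde 8 (not isolated), via dihydroxy aldehyde 9 (not isolated)
Conditions: 2-deoxy-D-ribose-5-phosphate aldolase (acetaldehyde-tolerant Escherichia coli variant, cell-free extract), 7 (2.5 equiv, fed over 8 h), triethanolamine buffer (0.1 M, pH 7.5), dimethyl sulfoxide (15 vol%), 25 °C
Reagents that add atoms: none
Why: The active-site lysine of the aldolase condenses with acetaldehyde 7 to an enamine that attacks the C3 carbonyl of 6, hydrolysis releases β-hydroxy aldehyde 8, and 8 is the acceptor for a second enamine to give 9, so that C3–C4 and C5–C6 are formed in sequence. The closest known reaction type is the aldolase-catalysed sequential aldol addition of two acetaldehyde donors to unbranched aliphatic aldehydes (acetaldehyde itself, 2-substituted acetaldehydes, 3-substituted propanals) that ends in a 2,4-dideoxypyranose lactol. The tetrahydropyran ring should close by 6-exo-trig hemiacetalisation of the C3 hydroxyl onto the C7 aldehyde of 9, a reversible step that takes the aldehyde out of further chain growth. C3 is set R in the first addition and C5 in the second (4R in 10, which becomes 5S in the target by a change of substituent priority only) by the fixed geometry of enamine and acceptor in the active site, the same carbonyl face being used each time and hence the syn diol, while the anomeric centre C7 stays uncontrolled and is erased later. The step needs 6 to serve only as acceptor and the chain to stop at two additions: the donor site admits nothing larger than a two- or three-carbon carbonyl compound, which excludes 6 with its arylmethyl group on the α-carbon, and the 1,5 spacing of the C3 hydroxyl and the C7 aldehyde secures the stop through lactol formation. Slow feeding of 7 is meant to hold back acetaldehyde self-trimerisation and enzyme inactivation, and the small polar methoxymethyl ethers lie remote from the carbonyl and keep 6 dispersible in buffered aqueous dimethyl sulfoxide.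

Step 6
Reactants: 11 1-(benzyloxy)-4-bromobenzene
Product: 12 [4-(benzyloxy)phenyl]magnesium bromide (used as its THF solution)
Conditions: Mg turnings, I2 (cat.), THF, 50 °C
Reagents that add atoms: magnesium, [Mg]
Why: Grignard reagent formation by insertion of magnesium into the aryl C–Br bond should be uneventful because the benzyl aryl ether is inert to the reagent.

Step 7
Reactants: 10 (4R,6R)-6-{2-[3-methoxy-4,5-bis(methoxymethoxy)phenyl]ethyl}tetrahydro-2H-pyran-2,4-diol; 12 [4-(benzyloxy)phenyl]magnesium bromide (3.5 equiv)
Product: 15 (3R,5R)-7-[4-(benzyloxy)phenyl]-1-[3-methoxy-4,5-bis(methoxymethoxy)phenyl]heptane-3,5,7-triyl triacetate (C7 epimers), via aldehyde dialkoxide 13 (not isolated), via magnesium trialkoxide 14 (not isolated)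
Conditions: THF, 0 °C to rt; then Ac2O (8 equiv), 4-(dimethylamino)pyridine (cat.), 0 °C to rt
Reagents that add atoms: acetic anhydride, CC(=O)OC(C)=O
Why: Two equivalents of 12 should deprotonate both hydroxyls of 10, the resulting magnesium lactolate opens by ring–chain equilibration to the aldehyde dialkoxide 13, a third equivalent adds to its C7 carbonyl to give trialkoxide 14 (Grignard addition to a lactol), and the three magnesium alkoxides are then acetylated in the same flask by nucleophilic acyl substitution; the new C7 carbinol forms without control, which does not matter because C7 ends as CH2, and C3 and C5 are not touched.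

Step 8
Reactants: 15 (3R,5R)-7-[4-(benzyloxy)phenyl]-1-[3-methoxy-4,5-bis(methoxymethoxy)phenyl]heptane-3,5,7-triyl triacetate
Product: 17 (3R,5S)-1-(3,4-dihydroxy-5-methoxyphenyl)-7-(4-hydroxyphenyl)heptane-3,5-diol, via diacetate 16 (not isolated)
Conditions: H2 (1 atm), Pd/C, EtOAc–AcOH (20:1), rt; filter, concentrate; then HCl in MeOH (ca. 1 M), argon, 40 °C
Reagents that add atoms: none
Why: Palladium-catalysed hydrogenolysis should cleave the benzyl ether and the electron-rich benzylic C7–OAc bond under conditions too mild to affect the aryl methoxymethyl ethers or the two alkyl acetates, and acid-catalysed transacetalisation and transesterification in methanol should then release the catechol and the two non-benzylic carbinols, whose C–O bonds are never broken, so that C3 (R) and C5 (S) are retained.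

Compound list
1 | 3,4-dihydroxy-5-methoxybenzaldehyde | COc1cc(C=O)cc(O)c1O | starting material
2 | 3-methoxy-4,5-bis(methoxymethoxy)benzaldehyde | COCOc1cc(C=O)cc(OC)c1OCOC | intermediate
3 | ethyl (triphenylphosphoranylidene)acetate | CCOC(=O)C=P(c1ccccc1)(c1ccccc1)c1ccccc1 | starting material
4 | ethyl (E)-3-[3-methoxy-4,5-bis(methoxymethoxy)phenyl]prop-2-enoate | CCOC(=O)/C=C/c1cc(OC)c(OCOC)c(OCOC)c1 | intermediate
5 | ethyl 3-[3-methoxy-4,5-bis(methoxymethoxy)phenyl]propanoate | CCOC(=O)CCc1cc(OC)c(OCOC)c(OCOC)c1 | intermediate
6 | 3-[3-methoxy-4,5-bis(methoxymethoxy)phenyl]propanal | COCOc1cc(CCC=O)cc(OC)c1OCOC | intermediate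
7 | acetaldehyde | CC=O | starting material
8 | (3R)-3-hydroxy-5-[3-methoxy-4,5-bis(methoxymethoxy)phenyl]pentanal | COCOc1cc(CC[C@@H](O)CC=O)cc(OC)c1OCOC | intermediate
9 | (3R,5R)-3,5-dihydroxy-7-[3-methoxy-4,5-bis(methoxymethoxy)phenyl]heptanal | COCOc1cc(CC[C@@H](O)C[C@@H](O)CC=O)cc(OC)c1OCOC | intermediate
10 | (4R,6R)-6-{2-[3-methoxy-4,5-bis(methoxymethoxy)phenyl]ethyl}tetrahydro-2H-pyran-2,4-diol (mixture of anomers) | COCOc1cc(CC[C@@H]2C[C@@H](O)CC(O)O2)cc(OC)c1OCOC | intermediate
11 | 1-(benzyloxy)-4-bromobenzene | Brc1ccc(OCc2ccccc2)cc1 | starting material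
12 | [4-(benzyloxy)phenyl]magnesium bromide | Br[Mg]c1ccc(OCc2ccccc2)cc1 | intermediate
13 | (3R,5R)-3,5-bis[(bromomagnesio)oxy]-7-[3-methoxy-4,5-bis(methoxymethoxy)phenyl]heptanal (bis(bromomagnesium) alkoxide of the open-chain form of 10) | COCOc1cc(CC[C@@H](O[Mg]Br)C[C@@H](O[Mg]Br)CC=O)cc(OC)c1OCOC | intermediate
14 | (3R,5R)-7-[4-(benzyloxy)phenyl]-3,5,7-tris[(bromomagnesio)oxy]-1-[3-methoxy-4,5-bis(methoxymethoxy)phenyl]heptane (C7 epimers) | COCOc1cc(CC[C@@H](O[Mg]Br)C[C@@H](O[Mg]Br)CC(O[Mg]Br)c2ccc(OCc3ccccc3)cc2)cc(OC)c1OCOC | intermediate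
15 | (3R,5R)-7-[4-(benzyloxy)phenyl]-1-[3-methoxy-4,5-bis(methoxymethoxy)phenyl]heptane-3,5,7-triyl triacetate (C7 epimers) | COCOc1cc(CC[C@@H](OC(C)=O)C[C@@H](OC(C)=O)CC(OC(C)=O)c2ccc(OCc3ccccc3)cc2)cc(OC)c1OCOC | intermediate
16 | (3R,5S)-7-(4-hydroxyphenyl)-1-[3-methoxy-4,5-bis(methoxymethoxy)phenyl]heptane-3,5-diyl diacetate | COCOc1cc(CC[C@@H](OC(C)=O)C[C@@H](OC(C)=O)CCc2ccc(O)cc2)cc(OC)c1OCOC | intermediate
17 | (3R,5S)-1-(3,4-dihydroxy-5-methoxyphenyl)-7-(4-hydroxyphenyl)heptane-3,5-diol | COc1cc(CC[C@@H](O)C[C@@H](O)CCc2ccc(O)cc2)cc(O)c1O | target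

Total step count: 8.
Longest linear sequence: 7 steps (steps 1 to 5, then 7 and 8, from 1 to 17); step 6 is a one-step side branch.

Steps most likely to fail

Step 5. The aldolase may not turn over an acceptor of this bulk, the sequence may stall after the first addition, or the enzyme may be inactivated by acetaldehyde and its condensation products before conversion is useful. The fallback replaces the enzyme by a catalytic asymmetric vinylogous aldol addition followed by substrate-controlled reduction. It sets out from 6. A Mukaiyama-type vinylogous aldol addition of 1-ethoxy-1,3-bis(trimethylsilyloxy)buta-1,3-diene under Ti(OiPr)4 and 1,1'-bi-2-naphthol catalysis, with the ligand enantiomer chosen to deliver the 5R carbinol and with an acidic work-up that removes the silyl groups, should give ethyl (5R)-5-hydroxy-7-[3-methoxy-4,5-bis(methoxymethoxy)phenyl]-3-oxoheptanoate F1. A 1,3-syn-selective chelation-controlled reduction (Et2BOMe, NaBH4, THF–MeOH, −78 °C; Narasaka–Prasad reduction) should then give ethyl (3R,5R)-3,5-dihydroxy-7-[3-methoxy-4,5-bis(methoxymethoxy)phenyl]heptanoate F2. Saponification with LiOH in aqueous THF and careful acidification should give (3R,5R)-3,5-dihydroxy-7-[3-methoxy-4,5-bis(methoxymethoxy)phenyl]heptanoic acid F3. Lactonisation in warm toluene with removal of water should give (4R,6R)-4-hydroxy-6-{2-[3-methoxy-4,5-bis(methoxymethoxy)phenyl]ethyl}tetrahydro-2H-pyran-2-one F4. Reduction of F4 with i-Bu2AlH (2.2 equiv, CH2Cl2, −78 °C) should stop at the lactol, where the fallback comes back to the route at 10.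

Step 7. The magnesium alkoxide of the ring-opened β-oxygenated aldehyde may undergo retro-aldol cleavage or be enolised by the basic aryl Grignard reagent faster than it is arylated, the lactolate may open too slowly, or the aggregated alkoxides may be acetylated incompletely in the flask. The fallback masks the β-oxygen before the addition and isolates the adduct; it sets out from 10. Silylation of both hydroxyls (TBSCl, imidazole, DMF) should give (4R,6R)-2,4-bis(tert-butyldimethylsilyloxy)-6-{2-[3-methoxy-4,5-bis(methoxymethoxy)phenyl]ethyl}tetrahydro-2H-pyran F5. Selective hydrolysis of the acetal-type anomeric silyl ether (AcOH, THF, H2O, 0 °C) should give (4R,6R)-4-(tert-butyldimethylsilyloxy)-6-{2-[3-methoxy-4,5-bis(methoxymethoxy)phenyl]ethyl}tetrahydro-2H-pyran-2-ol F6. Addition of 12 (2.2 equiv, THF, 0 °C) to F6, whose β-oxygen is now a silyl ether, followed by aqueous NH4Cl work-up should give (3R,5R)-7-[4-(benzyloxy)phenyl]-5-(tert-butyldimethylsilyloxy)-1-[3-methoxy-4,5-bis(methoxymethoxy)phenyl]heptane-3,7-diol F7. Desilylation with Bu4NF in THF should give (3R,5R)-7-[4-(benzyloxy)phenyl]-1-[3-methoxy-4,5-bis(methoxymethoxy)phenyl]heptane-3,5,7-triol F8. Conventional acetylation of F8 (Ac2O, pyridine, 4-(dimethylamino)pyridine, CH2Cl2) comes back to the route at 15.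

Step 8. Acid methanolysis of the two secondary acetates may be slow, and the long acid exposure would allow formaldehyde equivalents released from the methoxymethyl groups to bridge the syn diol as a methylene acetal or to alkylate the electron-rich rings, while the freed catechol may oxidise. The fallback separates the three deprotections and traps the methoxymethyl cation; it sets out from 15. Hydrogenolysis as in step 8 (H2, Pd/C, EtOAc–AcOH) is stopped at 16, which is isolated. Base-mediated methanolysis of the acetates (K2CO3, MeOH, argon), carried out while the catechol is still protected, should give (3R,5S)-7-(4-hydroxyphenyl)-1-[3-methoxy-4,5-bis(methoxymethoxy)phenyl]heptane-3,5-diol F9. Cleavage of the aryl methoxymethyl ethers of F9 with ZnBr2 and propane-1-thiol in CH2Cl2 at 0 °C, where the thiol captures the methoxymethyl cation irreversibly, comes back to the route at 17.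

Further compounds
F1 | step 5 | ethyl (5R)-5-hydroxy-7-[3-methoxy-4,5-bis(methoxymethoxy)phenyl]-3-oxoheptanoate | COCOc1cc(CC[C@@H](O)CC(=O)CC(=O)OCC)cc(OC)c1OCOC
F2 | step 5 | ethyl (3R,5R)-3,5-dihydroxy-7-[3-methoxy-4,5-bis(methoxymethoxy)phenyl]heptanoate | COCOc1cc(CC[C@@H](O)C[C@@H](O)CC(=O)OCC)cc(OC)c1OCOC
F3 | step 5 | (3R,5R)-3,5-dihydroxy-7-[3-methoxy-4,5-bis(methoxymethoxy)phenyl]heptanoic acid | COCOc1cc(CC[C@@H](O)C[C@@H](O)CC(=O)O)cc(OC)c1OCOC
F4 | step 5 | (4R,6R)-4-hydroxy-6-{2-[3-methoxy-4,5-bis(methoxymethoxy)phenyl]ethyl}tetrahydro-2H-pyran-2-one | COCOc1cc(CC[C@@H]2C[C@@H](O)CC(=O)O2)cc(OC)c1OCOC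
F5 | step 7 | (4R,6R)-2,4-bis(tert-butyldimethylsilyloxy)-6-{2-[3-methoxy-4,5-bis(methoxymethoxy)phenyl]ethyl}tetrahydro-2H-pyran | COCOc1cc(CC[C@@H]2C[C@@H](O[Si](C)(C)C(C)(C)C)CC(O[Si](C)(C)C(C)(C)C)O2)cc(OC)c1OCOC
F6 | step 7 | (4R,6R)-4-(tert-butyldimethylsilyloxy)-6-{2-[3-methoxy-4,5-bis(methoxymethoxy)phenyl]ethyl}tetrahydro-2H-pyran-2-ol | COCOc1cc(CC[C@@H]2C[C@@H](O[Si](C)(C)C(C)(C)C)CC(O)O2)cc(OC)c1OCOC
F7 | step 7 | (3R,5R)-7-[4-(benzyloxy)phenyl]-5-(tert-butyldimethylsilyloxy)-1-[3-methoxy-4,5-bis(methoxymethoxy)phenyl]heptane-3,7-diol | COCOc1cc(CC[C@@H](O)C[C@@H](O[Si](C)(C)C(C)(C)C)CC(O)c2ccc(OCc3ccccc3)cc2)cc(OC)c1OCOC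
F8 | step 7 | (3R,5R)-7-[4-(benzyloxy)phenyl]-1-[3-methoxy-4,5-bis(methoxymethoxy)phenyl]heptane-3,5,7-triol | COCOc1cc(CC[C@@H](O)C[C@@H](O)CC(O)c2ccc(OCc3ccccc3)cc2)cc(OC)c1OCOC
F9 | step 8 | (3R,5S)-7-(4-hydroxyphenyl)-1-[3-methoxy-4,5-bis(methoxymethoxy)phenyl]heptane-3,5-diol | COCOc1cc(CC[C@@H](O)C[C@@H](O)CCc2ccc(O)cc2)cc(OC)c1OCOC
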